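**Retrosynthetic overview**

1. Numbering: the five-membered ring is C1(O)–C2–C3(CH3)–C9=C10(iPr), the seven-membered ring is C3–C4–C5(=O)–C6(CH3)(O)–C7–C8–C9. The strategy rests on the cyclopentenol C1–C2–C3–C9=C10 being the formal [3+2] adduct of an enal (C1–C3) and an isopropyl alkyne (C9≡C10) that are joined by the chain C4–C8.
2. Endgame: both angelates and the C5 ketone follow the ring construction (C1–OH esterified, C5/C6 acetonide removed, C5–OH oxidised, tertiary C6–OH esterified); one batch of the angeloyl mixed anhydride 21 serves both esterifications.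
3. Key disconnection: C3–C9 and C1–C10 of bicyclic cyclopentenol 19 are formed in one nickel reductive [3+2] bicyclisation of the acyclic (E)-alkynyl enal 18. The seven-membered ring closes first (oxidative cyclisation), the five-membered ring second (alkenylnickel addition to the aldehyde).
4. Enal 18 comes from terminal alkyne 14 by methylalumination and formaldehyde trapping (E-C2=C3 with its methyl, and C1), then allylic oxidation.
5. C5 comes from methyl (R)-glycidate, opened at C4 by a silylacetylide. C6 is set by chelate-controlled methyl addition to α-hydroxy ketone 11, which is made from Weinreb amide 9 and the Grignard reagent of bromide 4 (C7–C10 and the isopropyl group).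

Key step: step 11

Remark: which enantiomer of the chiral monophosphine is matched with the substrate at C3 cannot be foreseen; the hand of neomenthyldiphenylphosphine is chosen to deliver 19.

**Route**

Step 1
Reactants: 1 3-methylbut-1-yne
Product: 3 5-methylhex-3-yn-1-ol, via lithium acetylide 2 (not isolated)
Conditions: n-BuLi, THF, −78 °C; ethylene oxide, DMPU, −78 °C → rt
Reagents that add atoms: ethylene oxide, C1CO1
Why: Alkylation of a lithium acetylide by epoxide opening of ethylene oxide gives the homopropargylic alcohol that carries C7–C10 and the isopropyl group; no stereocentre is formed.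

Step 2
Reactants: 3 5-methylhex-3-yn-1-ol
Product: 4 1-bromo-5-methylhex-3-yne
Conditions: CBr4, PPh3, CH2Cl2, 0 °C
Reagents that add atoms: carbon tetrabromide, BrC(Br)(Br)Br
Why: The Appel reaction converts the primary alcohol into the bromide under neutral conditions that leave the internal alkyne untouched.

Step 3
Reactants: 5 ethynyltrimethylsilane; 6 methyl (R)-oxirane-2-carboxylate (methyl (R)-glycidate)
Product: 8 methyl (R)-2-hydroxy-5-(trimethylsilyl)pent-4-ynoate, via lithium silylacetylide 7 (not isolated)
Conditions: 5, n-BuLi, THF, −78 °C; BF3·OEt2; then 6, −78 °C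
Reagents that add atoms: none
Why: In this Yamaguchi–Hirao alkynylation the BF3-activated epoxide is opened at its unsubstituted CH2 (C4) while the ester survives at −78 °C, and C5 keeps the (R) configuration of the glycidate because its C–O bond is not touched.

Step 4
Reactants: 8 methyl (R)-2-hydroxy-5-(trimethylsilyl)pent-4-ynoate
Product: 9 (R)-2-hydroxy-N-methoxy-N-methyl-5-(trimethylsilyl)pent-4-ynamide
Conditions: MeNH(OMe)·HCl, iPrMgCl, THF, −20 → 0 °C
Reagents that add atoms: N,O-dimethylhydroxylamine hydrochloride, CNOC.Cl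
Why: Weinreb amide formation by aminolysis of the ester with the magnesium amide should proceed with the free hydroxyl carried as its magnesium alkoxide, which also protects C5 from epimerisation.

Step 5
Reactants: 4 1-bromo-5-methylhex-3-yne; 9 (R)-2-hydroxy-N-methoxy-N-methyl-5-(trimethylsilyl)pent-4-ynamide
Product: 11 (4R)-4-hydroxy-10-methyl-1-(trimethylsilyl)undeca-1,8-diyn-5-one, via Grignard reagent 10 (not isolated)
Conditions: 4, Mg, THF, rt; then 9, THF, 0 °C → rt
Reagents that add atoms: none
Why: In this Weinreb ketone synthesis the chelated tetrahedral adduct collapses only on work-up, so the Grignard reagent should add once and give the α-hydroxy ketone with C7–C10 attached to C6.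

Step 6
Reactants: 11 (4R)-4-hydroxy-10-methyl-1-(trimethylsilyl)undeca-1,8-diyn-5-one
Product: 12 (4R,5S)-5,10-dimethyl-1-(trimethylsilyl)undeca-1,8-diyne-4,5-diol
Conditions: MeMgBr, CH2Cl2–Et2O, −78 °C
Reagents that add atoms: methylmagnesium bromide, C[Mg]Br
Why: In this chelation-controlled Grignard addition (Cram cyclic model) the magnesium alkoxide at C5 and the C6 carbonyl form a five-membered chelate and methyl adds from the face of the C5 hydrogen, which should set C6 as (S) with C4 and C7 cis on the later dioxolane.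

Step 7
Reactants: 12 (4R,5S)-5,10-dimethyl-1-(trimethylsilyl)undeca-1,8-diyne-4,5-diol
Product: 13 trimethyl{3-[(4R,5S)-2,2,5-trimethyl-5-(5-methylhex-3-yn-1-yl)-1,3-dioxolan-4-yl]prop-1-yn-1-yl}silane
Conditions: 2,2-dimethoxypropane, PPTS (cat.), CH2Cl2, rt
Reagents that add atoms: 2,2-dimethoxypropane, COC(C)(C)OC
Why: Acid-catalysed transketalisation converts the secondary/tertiary 1,2-diol into its acetonide without touching either stereocentre.

Step 8
Reactants: 13 the silylalkyne acetonide
Product: 14 (4S,5R)-2,2,4-trimethyl-4-(5-methylhex-3-yn-1-yl)-5-(prop-2-yn-1-yl)-1,3-dioxolane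
Conditions: K2CO3, MeOH, rt
Reagents that add atoms: none
Why: Base-catalysed methanolysis of the alkynyl C–Si bond frees the terminal alkyne while the acetonide and the internal alkyne are inert.

Step 9
Reactants: 14 the terminal alkyne acetonide
Product: 17 (E)-3-methyl-4-[(4R,5S)-2,2,5-trimethyl-5-(5-methylhex-3-yn-1-yl)-1,3-dioxolan-4-yl]but-2-en-1-ol, via alkenylalane 15 (not isolated), via lithium alanate 16 (not isolated)
Conditions: Me3Al, Cp2ZrCl2 (0.25 equiv), CH2Cl2, 0 °C → rt; then n-BuLi, THF, −78 °C; (CH2O)n, −78 °C → rt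
Reagents that add atoms: trimethylaluminium, C[Al](C)C; paraformaldehyde (formaldehyde unit), C=O
Why: The zirconium-catalysed Negishi carboalumination adds methyl and aluminium syn across the terminal alkyne with methyl on C3, much faster than across the internal dialkyl alkyne, and the alanate is trapped by formaldehyde with retention, which fixes the E alkene and installs C1.

Step 10
Reactants: 17 the (E)-allylic alcohol
Product: 18 (E)-3-methyl-4-[(4R,5S)-2,2,5-trimethyl-5-(5-methylhex-3-yn-1-yl)-1,3-dioxolan-4-yl]but-2-enal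
Conditions: MnO2, CH2Cl2, rt
Reagents that add atoms: none
Why: Allylic oxidation with MnO2 should give the enal without E/Z isomerisation or over-oxidation.

Step 11
Reactants: 18 the (E)-alkynyl enal
Product: 19 (2S,6S,7R,8aR)-3-isopropyl-6,8a-dimethyl-6,7-(isopropylidenedioxy)-1,2,4,5,6,7,8,8a-octahydroazulen-2-ol (azulene positions 2, 8a, 7, 6 = route atoms C1, C3, C5, C6)
Conditions: Ni(COD)2 (20 mol %), neomenthyldiphenylphosphine (40 mol %, the enantiomer that furnishes the (R) configuration at C3), Et3B (4 equiv), MeOH–THF (1:8), 50 °C, slow addition of 18 (0.005 M)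
Reagents that add atoms: none
Why: Proposed new method: zerovalent nickel binds the enal and the alkyne of 18 and oxidative cyclisation joins the enal β-carbon C3 to alkyne carbon C9, giving an O-bound nickel enolate metallacycle with nickel on C10; methanol protonates the enolate at C2, the C10 alkenylnickel adds to the freed C1 aldehyde, and Et3B returns nickel to the zerovalent state by ethyl transfer, β-hydride elimination and O–H reductive elimination. The closest known reaction is the nickel-catalysed reductive [3+2] cycloaddition of enals with alkynes, established between separate partners and for alkynyl enals with three-atom tethers, but not for a five-atom tether or a β,β-disubstituted enal. The seven-membered ring closes in the oxidative cyclisation (exo mode, C3–C9 across the C4–C8 tether) and the five-membered ring in the intramolecular 1,2-addition of the alkenylnickel to the aldehyde (C10–C1), which leaves the C9=C10 alkene tetrasubstituted. C3 (R, quaternary) is set in the oxidative cyclisation by the enal face that the chiral monophosphine on nickel selects, assisted by the fixed E geometry and the cis-dioxolane; C1 (S) is set in the aldehyde addition relative to C3, with the carbonyl oxygen turned away from the C4 methylene of the new ring. The step needs cyclisation to outrun oligomerisation, aldehyde–alkyne reductive coupling and conjugate reduction: the cis C5–C6 acetonide folds the tether so that the two π-systems meet, and slow addition keeps the substrate dilute.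

Step 12
Reactants: 20 angelic acid
Product: 21 (Z)-2-methylbut-2-enoic 2,4,6-trichlorobenzoic anhydride
Conditions: 2,4,6-trichlorobenzoyl chloride, Et3N, toluene, 0 °C → rt; filtered under argon; made in one batch sized for steps 13 and 16 and kept as a dry toluene solution at −20 °C
Reagents that add atoms: 2,4,6-trichlorobenzoyl chloride, O=C(Cl)c1c(Cl)cc(Cl)cc1Cl
Why: Acylation of triethylammonium angelate by the hindered aroyl chloride (first stage of the Yamaguchi esterification) gives the mixed anhydride without heat or a nucleophilic catalyst, so the Z alkene should not isomerise, and in the absence of nucleophiles the filtered solution should keep without disproportionation.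

Step 13
Reactants: 19 the bicyclic cyclopentenol; 21 the angeloyl mixed anhydride
Product: 22 (2S,6S,7R,8aR)-3-isopropyl-6,8a-dimethyl-6,7-(isopropylidenedioxy)-1,2,4,5,6,7,8,8a-octahydroazulen-2-yl (Z)-2-methylbut-2-enoate
Conditions: 21 (toluene solution), Et3N, toluene, 80 °C
Reagents that add atoms: none
Why: In this Yamaguchi-type esterification, run without a nucleophilic catalyst, the secondary allylic alcohol should attack the less hindered angeloyl carbonyl of the mixed anhydride, with retention at C1 because its C–O bond is not touched and without angelate-to-tiglate isomerisation; Et3N takes up the released aroic acid so that the acetonide is not exposed to it.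

Step 14
Reactants: 22 the C1 angelate acetonide
Product: 23 (2S,6S,7R,8aS)-6,7-dihydroxy-3-isopropyl-6,8a-dimethyl-1,2,4,5,6,7,8,8a-octahydroazulen-2-yl (Z)-2-methylbut-2-enoate
Conditions: AcOH–H2O (4:1), 40 °C
Reagents that add atoms: none
Why: Mild acid hydrolysis of the acetonide should free the cis-diol, and aqueous acetic acid at moderate temperature is chosen so that the allylic ester does not ionise.

Step 15
Reactants: 23 the diol
Product: 24 (2S,6S,8aR)-6-hydroxy-3-isopropyl-6,8a-dimethyl-7-oxo-1,2,4,5,6,7,8,8a-octahydroazulen-2-yl (Z)-2-methylbut-2-enoate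
Conditions: 2-iodoxybenzoic acid (IBX), DMSO, rt
Reagents that add atoms: none
Why: IBX oxidation converts the only secondary alcohol (C5) into the ketone without cleaving the 1,2-diol, and the tertiary C6 hydroxyl cannot be oxidised.

Step 16
Reactants: 24 the α-hydroxy ketone; 21 the angeloyl mixed anhydride
Product: 26 (2S,6S,8aR)-3-isopropyl-6,8a-dimethyl-7-oxo-1,2,4,5,6,7,8,8a-octahydroazulene-2,6-diyl bis[(Z)-2-methylbut-2-enoate] (CNP0193302.1), via lithium C6-alkoxide 25 (not isolated)
Conditions: 24, LiN(SiMe3)2, THF, −78 °C; then 21 (toluene solution from step 12), −78 → 0 °C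
Reagents that add atoms: none
Why: O-Acylation of the lithium tertiary alkoxide by the mixed anhydride should occur at the unhindered angeloyl carbonyl, and the low temperature and absence of nucleophilic amine catalysts should suppress Z-to-E isomerisation and α-ketol rearrangement.

**Compound list**

1 | 3-methylbut-1-yne | CC(C)C#C | starting material
2 | lithium 3-methylbut-1-yn-1-ide | [Li]C#CC(C)C | intermediate (not isolated)
3 | 5-methylhex-3-yn-1-ol | CC(C)C#CCCO | intermediate
4 | 1-bromo-5-methylhex-3-yne | CC(C)C#CCCBr | intermediate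
5 | ethynyltrimethylsilane | C#C[Si](C)(C)C | starting material
6 | methyl (R)-oxirane-2-carboxylate (methyl (R)-glycidate) | COC(=O)[C@H]1CO1 | starting material
7 | lithium (trimethylsilyl)acetylide | [Li]C#C[Si](C)(C)C | intermediate (not isolated)
8 | methyl (R)-2-hydroxy-5-(trimethylsilyl)pent-4-ynoate | COC(=O)[C@H](O)CC#C[Si](C)(C)C | intermediate
9 | (R)-2-hydroxy-N-methoxy-N-methyl-5-(trimethylsilyl)pent-4-ynamide | CON(C)C(=O)[C@H](O)CC#C[Si](C)(C)C | intermediate
10 | (5-methylhex-3-yn-1-yl)magnesium bromide | CC(C)C#CCC[Mg]Br | intermediate (not isolated)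
11 | (4R)-4-hydroxy-10-methyl-1-(trimethylsilyl)undeca-1,8-diyn-5-one | CC(C)C#CCCC(=O)[C@H](O)CC#C[Si](C)(C)C | intermediate
12 | (4R,5S)-5,10-dimethyl-1-(trimethylsilyl)undeca-1,8-diyne-4,5-diol | CC(C)C#CCC[C@](C)(O)[C@H](O)CC#C[Si](C)(C)C | intermediate
13 | trimethyl{3-[(4R,5S)-2,2,5-trimethyl-5-(5-methylhex-3-yn-1-yl)-1,3-dioxolan-4-yl]prop-1-yn-1-yl}silane | C[Si](C)(C)C#CC[C@H]1OC(C)(C)O[C@@]1(C)CCC#CC(C)C | intermediate
14 | (4S,5R)-2,2,4-trimethyl-4-(5-methylhex-3-yn-1-yl)-5-(prop-2-yn-1-yl)-1,3-dioxolane | C#CC[C@H]1OC(C)(C)O[C@@]1(C)CCC#CC(C)C | intermediate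
15 | dimethyl{(E)-2-methyl-3-[(4R,5S)-2,2,5-trimethyl-5-(5-methylhex-3-yn-1-yl)-1,3-dioxolan-4-yl]prop-1-en-1-yl}alane | C[Al](C)/C=C(\C)C[C@H]1OC(C)(C)O[C@@]1(C)CCC#CC(C)C | intermediate (not isolated)
16 | lithium butyl(dimethyl){(E)-2-methyl-3-[(4R,5S)-2,2,5-trimethyl-5-(5-methylhex-3-yn-1-yl)-1,3-dioxolan-4-yl]prop-1-en-1-yl}alanate | [Li+].CCCC[Al-](C)(C)/C=C(\C)C[C@H]1OC(C)(C)O[C@@]1(C)CCC#CC(C)C | intermediate (not isolated)
17 | (E)-3-methyl-4-[(4R,5S)-2,2,5-trimethyl-5-(5-methylhex-3-yn-1-yl)-1,3-dioxolan-4-yl]but-2-en-1-ol | OC/C=C(\C)C[C@H]1OC(C)(C)O[C@@]1(C)CCC#CC(C)C | intermediate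
18 | (E)-3-methyl-4-[(4R,5S)-2,2,5-trimethyl-5-(5-methylhex-3-yn-1-yl)-1,3-dioxolan-4-yl]but-2-enal | O=C/C=C(\C)C[C@H]1OC(C)(C)O[C@@]1(C)CCC#CC(C)C | intermediate
19 | (2S,6S,7R,8aR)-3-isopropyl-6,8a-dimethyl-6,7-(isopropylidenedioxy)-1,2,4,5,6,7,8,8a-octahydroazulen-2-ol | O[C@H]1C[C@]2(C)C[C@H]3OC(C)(C)O[C@@]3(C)CCC2=C1C(C)C | intermediate
20 | angelic acid, (Z)-2-methylbut-2-enoic acid | C/C=C(/C)C(=O)O | starting material
21 | (Z)-2-methylbut-2-enoic 2,4,6-trichlorobenzoic anhydride | C/C=C(/C)C(=O)OC(=O)c1c(Cl)cc(Cl)cc1Cl | intermediate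
22 | (2S,6S,7R,8aR)-3-isopropyl-6,8a-dimethyl-6,7-(isopropylidenedioxy)-1,2,4,5,6,7,8,8a-octahydroazulen-2-yl (Z)-2-methylbut-2-enoate | C/C=C(/C)C(=O)O[C@H]1C[C@]2(C)C[C@H]3OC(C)(C)O[C@@]3(C)CCC2=C1C(C)C | intermediate
23 | (2S,6S,7R,8aS)-6,7-dihydroxy-3-isopropyl-6,8a-dimethyl-1,2,4,5,6,7,8,8a-octahydroazulen-2-yl (Z)-2-methylbut-2-enoate | C/C=C(/C)C(=O)O[C@H]1C[C@]2(C)C[C@@H](O)[C@@](C)(O)CCC2=C1C(C)C | intermediate
24 | (2S,6S,8aR)-6-hydroxy-3-isopropyl-6,8a-dimethyl-7-oxo-1,2,4,5,6,7,8,8a-octahydroazulen-2-yl (Z)-2-methylbut-2-enoate | C/C=C(/C)C(=O)O[C@H]1C[C@]2(C)CC(=O)[C@@](C)(O)CCC2=C1C(C)C | intermediate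
25 | lithium C6-alkoxide of 24 | [Li+].C/C=C(/C)C(=O)O[C@H]1C[C@]2(C)CC(=O)[C@@](C)([O-])CCC2=C1C(C)C | intermediate (not isolated)
26 | (2S,6S,8aR)-3-isopropyl-6,8a-dimethyl-7-oxo-1,2,4,5,6,7,8,8a-octahydroazulene-2,6-diyl bis[(Z)-2-methylbut-2-enoate] | C/C=C(/C)C(=O)O[C@H]1C[C@]2(C)CC(=O)[C@@](C)(OC(=O)/C(C)=C\C)CCC2=C1C(C)C | target

**Step count and risks**

Total steps: 16. Longest linear sequence: 13 steps (steps 3–11 and 13–16 from 5 and 6; the bromide branch, steps 1–2, joins at step 5, and the acyl donor from step 12 joins at steps 13 and 16).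

Steps most likely to fail:

Step 11. The oxidative cyclisation to a seven-membered ring with a quaternary C3 may be outrun by oligomerisation or simple reduction, or the face at C3 may be poorly controlled. The fallback sets out from 14 and comes back at 19. Alane 15 is made as in step 9 but quenched with water, which should give (4S,5R)-2,2,4-trimethyl-4-(5-methylhex-3-yn-1-yl)-5-(2-methylprop-2-en-1-yl)-1,3-dioxolane F1. An intramolecular Pauson–Khand reaction ([RhCl(CO)2]2 cat., CO 1 atm, toluene, 110 °C, high dilution) then joins C3 to C9 and inserts CO as C1 between C2 and C10, the closure again relying on the cis-dioxolane fold, to give (6S,7R,8aS)-3-isopropyl-6,8a-dimethyl-6,7-(isopropylidenedioxy)-4,5,6,7,8,8a-hexahydroazulen-2(1H)-one F2. Luche reduction (NaBH4, CeCl3·7H2O, MeOH, −78 °C) should give 19. If hydride delivery, or the nickel step itself, leads to the C1 epimer (2R,6S,7R,8aR)-3-isopropyl-6,8a-dimethyl-6,7-(isopropylidenedioxy)-1,2,4,5,6,7,8,8a-octahydroazulen-2-ol F3, a Mitsunobu esterification with 20 (PPh3, DIAD, toluene) inverts C1 and enters the route at 22.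

Step 16. Acylation of the hindered tertiary alkoxide may be slow, the stored acyl donor may disproportionate, and α-ketol rearrangement or Z-to-E isomerisation of the acyl group may compete. The fallback sets out from 24 and comes back at 26, building the angelate on the oxygen instead of transferring it. Acylation with 2-[bis(2,2,2-trifluoroethoxy)phosphoryl]propanoyl chloride and Et3N (CH2Cl2, 0 °C, through the derived ketene, which reacts even with tertiary alcohols) should give (2S,6S,8aR)-6-{2-[bis(2,2,2-trifluoroethoxy)phosphoryl]propanoyloxy}-3-isopropyl-6,8a-dimethyl-7-oxo-1,2,4,5,6,7,8,8a-octahydroazulen-2-yl (Z)-2-methylbut-2-enoate F4, as a mixture of epimers at the phosphonate carbon. A Still–Gennari olefination with acetaldehyde (KN(SiMe3)2, 18-crown-6, THF, −78 °C) then forms the Z-trisubstituted enoate and gives 26. The hindered C5 ketone is not expected to compete with acetaldehyde at this temperature.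

Step 9. Chemoselectivity between the two alkynes may be lost, or the acetonide may be cleaved by Me3Al. The fallback sets out from 14 and comes back at 17. Deprotonation with n-BuLi and addition to paraformaldehyde should give 4-[(4R,5S)-2,2,5-trimethyl-5-(5-methylhex-3-yn-1-yl)-1,3-dioxolan-4-yl]but-2-yn-1-ol F5. Hydroxyl-directed trans-hydroalumination with NaAlH2(OCH2CH2OCH3)2 (THF, 0 °C), which does not touch the isolated internal alkyne, followed by iodine, should give (Z)-3-iodo-4-[(4R,5S)-2,2,5-trimethyl-5-(5-methylhex-3-yn-1-yl)-1,3-dioxolan-4-yl]but-2-en-1-ol F6. Coupling with Me2CuLi (Et2O, 0 °C) replaces iodine by methyl with retention and gives 17.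

Further compounds
F1 | step 11 | (4S,5R)-2,2,4-trimethyl-4-(5-methylhex-3-yn-1-yl)-5-(2-methylprop-2-en-1-yl)-1,3-dioxolane | C=C(C)C[C@H]1OC(C)(C)O[C@@]1(C)CCC#CC(C)C
F2 | step 11 | (6S,7R,8aS)-3-isopropyl-6,8a-dimethyl-6,7-(isopropylidenedioxy)-4,5,6,7,8,8a-hexahydroazulen-2(1H)-one | O=C1C[C@]2(C)C[C@H]3OC(C)(C)O[C@@]3(C)CCC2=C1C(C)C
F3 | step 11 | (2R,6S,7R,8aR)-3-isopropyl-6,8a-dimethyl-6,7-(isopropylidenedioxy)-1,2,4,5,6,7,8,8a-octahydroazulen-2-ol | O[C@@H]1C[C@]2(C)C[C@H]3OC(C)(C)O[C@@]3(C)CCC2=C1C(C)C
F4 | step 16 | (2S,6S,8aR)-6-{2-[bis(2,2,2-trifluoroethoxy)phosphoryl]propanoyloxy}-3-isopropyl-6,8a-dimethyl-7-oxo-1,2,4,5,6,7,8,8a-octahydroazulen-2-yl (Z)-2-methylbut-2-enoate (both epimers at the phosphonate carbon) | C/C=C(/C)C(=O)O[C@H]1C[C@]2(C)CC(=O)[C@@](C)(OC(=O)C(C)P(=O)(OCC(F)(F)F)OCC(F)(F)F)CCC2=C1C(C)C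
F5 | step 9 | 4-[(4R,5S)-2,2,5-trimethyl-5-(5-methylhex-3-yn-1-yl)-1,3-dioxolan-4-yl]but-2-yn-1-ol | OCC#CC[C@H]1OC(C)(C)O[C@@]1(C)CCC#CC(C)C
F6 | step 9 | (Z)-3-iodo-4-[(4R,5S)-2,2,5-trimethyl-5-(5-methylhex-3-yn-1-yl)-1,3-dioxolan-4-yl]but-2-en-1-ol | OC/C=C(\I)C[C@H]1OC(C)(C)O[C@@]1(C)CCC#CC(C)C
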